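The earlier runs and the new flask stem from a simulated flask for an exercise; the scatter is artificial.

Split the decay of the electrophile in the gamma run into two routes before carrying it to a new flask.

| flask | electrophile | nucleophile | remark | time |
|---|---|---|---|---|
| gamma | 10 mM | 66 mM | run made earlier |  |
| green | 10 mM | 20.0 mM |  | 12 min |
| grey | 10 mM | 40.0 mM |  | 12 min |
| ochre | 10 mM | 80.0 mM |  | 12 min |

- gamma (time / min: electrophile / %, product / %): 0.500: 90.7, 7.3; 0.833: 85.9, 13.0; 1.50: 75.8, 20.3; 3.00: 58.2, 34.9; 6.00: 35.4, 53.6

(standard deviation of a reading: 0.5 percentage points)

- what has gone from electrophile into another species counts as reacted, even if it can come back

* part of the electrophile that has reacted at the end, green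
* part of the electrophile that has reacted at the end, grey
* part of the electrophile that has reacted at the end, ochre
* what raising the concentration of nucleophile from its lowest to its highest value here does to the part of the electrophile that has reacted (changes below 5 percentage points count as none) (no change / it falls / it rises)

Begin with the main step by itself, electrophile with nucleophile in excess (pseudo-first-order). The last gamma reading gives a rate of 0.173 /min, and scaling that from 66 mM to 20.0 mM of nucleophile gives 46.7% reacted in green after 12 min.

Now add one process. At 6.00 min, 17.0% of the reacted electrophile in the gamma run is not product, and this reckoning reads that as a parallel loss, assumed free of nucleophile, though one nucleophile level cannot prove that. The reading then splits into a side rate of 0.0295 /min and a main rate of 0.00218 /mM/min. Their ratio is the crossover nucleophile, the level at which both routes use electrophile equally fast: 13.5 mM. In this reckoning the total rate is the side rate times one plus nucleophile over crossover, so it stays near the side rate far below the crossover and grows with nucleophile far above it. That gives 58.3% for green, 75.3% for grey and 91.3% for ochre.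

Last comes the falling nucleophile. Taking one nucleophile as used per product, this reckoning puts the mean level in green 1.74 mM below its charge, and that lowers its green value to 56.4%.

The forecast gives 47%, 72% and 92%, with the trend it rises, and it reads the gap as “a parallel unseen side channel”. Its green value stands below the reckoning here.

The flask gives 57.4% for green, 74.0% for grey and 90.8% for ochre. With nucleophile raised from 20.0 mM to 80.0 mM, the part reacted changes thus: it rises, by 33 percentage points.

    electrophile + nucleophile → acid set free + product (k = 0.0402 /M/s)
    nucleophile + acid set free ⇌ protonated nucleophile, settled at all times (K = 3100 /M)
    electrophile ⇌ dormant form (K = 20.9, k = 5.40 × 10⁻⁴ /s)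

Ochre stands at 90.8% against 57.4% for the same run with green's nucleophile, and that difference in nucleophile is the main reason for the rise. For ochre the crossover gives a ratio of main to side route of 5.93, and just after the start the path to product uses electrophile at 6.0 times the forward rate of the path to the dormant form. Ochre read early, at 3.0 min, has 47.4% reacted; the crossover assigns 85.6% of that to product, which is 40.6% of the charge, and that flask holds 40.3%.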